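**Strategy.** Everything rests on cutting ring C between C3 and C4. Written as its silyl enol ether, the C4 ketone makes this bond a C3=C4 double bond inside the ring. Olefin metathesis can form that bond from a vinyl group on C2 and the enol ether of an acetyl group on C4a. One operation thus closes the oxygen heterocycle and leaves the C2 stereocentre, set earlier, untouched. The substrate is the (S)-1-(3,4,5-trimethoxyphenyl)allyl ether of a ring A acetophenone tert-butyldimethylsilyl enol ether that already bears the C6 prenyl and C7 methoxy groups. O5 is carried as a methoxymethyl ether, so one mild acid treatment afterwards releases the ketone and the C5 hydroxyl together.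

Key step: step 8

Remark: flavanone numbering (O1, C2, C3, C4, C4a, C5 to C8, C8a) is used for ring positions throughout; compounds 1, 3 and 8 are taken as commercial.

Remark: O5 is protected as a methoxymethyl ether and not as a methyl ether, because a late cleavage of a 5-O-methyl ether would need a boron or aluminium halide in the presence of the prenyl alkene, the benzylic C2–O1 bond and four other methyl ethers.

Remark: the (Sa,Sc,Sc) ligand in step 6 is specified on the premise that the (Ra,Rc,Rc) form of this catalyst family leads to (R)-1-arylallyl aryl ethers; the configuration of 12 is to be verified at that stage and the antipodal ligand used if the premise proves wrong.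

**Step 1**
Reactants: 1 2',6'-dihydroxy-4'-methoxyacetophenone
Product: 2 1-[2-hydroxy-4-methoxy-6-(methoxymethoxy)phenyl]ethanone
Conditions: MOMCl (1.1 equiv), i-Pr2NEt, CH2Cl2, 0 °C to rt
Reagents that add atoms: chloromethyl methyl ether, COCCl
Why: Methoxymethylation of a phenol (Williamson-type O-alkylation): the two hydroxyls of 1 are equivalent, and once one is capped the other is held in a strong hydrogen bond to the acetyl carbonyl and reacts far more slowly, so one equivalent of reagent should stop at the mono-ether.

**Step 2**
Reactants: 2 1-[2-hydroxy-4-methoxy-6-(methoxymethoxy)phenyl]ethanone; 3 prenyl bromide (1-bromo-3-methylbut-2-ene)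
Product: 4 1-[4-methoxy-2-(methoxymethoxy)-6-(3-methylbut-2-enyloxy)phenyl]ethanone
Conditions: K2CO3, acetone, reflux
Reagents that add atoms: none
Why: Williamson ether synthesis: carbonate deprotonates the chelated phenol and the phenoxide displaces bromide from the primary allylic halide at oxygen, the acetal and the ketone being inert to K2CO3.

**Step 3**
Reactants: 4 1-[4-methoxy-2-(methoxymethoxy)-6-(3-methylbut-2-enyloxy)phenyl]ethanone
Product: 7 1-[6-hydroxy-4-methoxy-2-(methoxymethoxy)-3-(3-methylbut-2-enyl)phenyl]ethanone, via ortho-dienone 5 (not isolated), via para-dienone 6 (not isolated)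
Conditions: PhNEt2, 200 °C (sealed tube), Ar
Reagents that add atoms: none
Why: Tandem aromatic Claisen and Cope rearrangements (para-Claisen rearrangement): the first [3,3] shift places a 1,1-dimethylallyl group on the free ortho carbon, the congested dienone 5 undergoes a second [3,3] shift to the para carbon faster than it enolises, and tautomerisation of 6 gives the normal prenyl group at C6 between the two alkoxy groups while regenerating the phenol needed for step 6, as is established for closely related 2-prenyloxy-4,6-dialkoxyacetophenones.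

**Step 4**
Reactants: 8 methyl (E)-3,4,5-trimethoxycinnamate
Product: 9 (E)-3-(3,4,5-trimethoxyphenyl)prop-2-en-1-ol
Conditions: i-Bu2AlH (2.3 equiv), CH2Cl2, −78 to 0 °C; aq. KNaC4H4O6 work-up
Reagents that add atoms: none
Why: 1,2-Reduction of a conjugated ester with an electrophilic aluminium hydride, which at low temperature reduces the ester to the allylic alcohol without touching the alkene or its E geometry.

**Step 5**
Reactants: 9 (E)-3-(3,4,5-trimethoxyphenyl)prop-2-en-1-ol
Product: 10 methyl (E)-3-(3,4,5-trimethoxyphenyl)prop-2-enyl carbonate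
Conditions: ClCO2Me, pyridine, CH2Cl2, 0 °C
Reagents that add atoms: methyl chloroformate, COC(=O)Cl
Why: Acylation of a primary alcohol with a chloroformate under pyridine catalysis, giving the linear allylic methyl carbonate that serves as the electrophile in step 6.

**Step 6**
Reactants: 7 1-[6-hydroxy-4-methoxy-2-(methoxymethoxy)-3-(3-methylbut-2-enyl)phenyl]ethanone; 10 methyl (E)-3-(3,4,5-trimethoxyphenyl)prop-2-enyl carbonate
Product: 12 1-[4-methoxy-2-(methoxymethoxy)-3-(3-methylbut-2-enyl)-6-{[(1S)-1-(3,4,5-trimethoxyphenyl)prop-2-en-1-yl]oxy}phenyl]ethanone, via sodium aryloxide 11 (not isolated)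
Conditions: NaH (1.0 equiv), THF, 0 °C; then 10 (1.2 equiv), [Ir(cod)Cl]2 (2 mol %; cod = 1,5-cyclooctadiene), (Sa,Sc,Sc)-(1,1'-binaphthalene-2,2'-diyl) N,N-bis(1-phenylethyl)phosphoramidite (4 mol %, preactivated with n-PrNH2), THF, 50 °C
Reagents that add atoms: none
Why: Iridium-catalysed enantioselective allylic etherification: the cyclometalated iridium phosphoramidite complex ionises the linear carbonate to an η3-allyl intermediate that the aryloxide attacks at the aryl-substituted terminus anti to the metal, so that the branched ether forms and the chiral ligand fixes C2 as S.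

**Step 7**
Reactants: 12 1-[4-methoxy-2-(methoxymethoxy)-3-(3-methylbut-2-enyl)-6-{[(1S)-1-(3,4,5-trimethoxyphenyl)prop-2-en-1-yl]oxy}phenyl]ethanone
Product: 13 tert-butyl({1-[4-methoxy-2-(methoxymethoxy)-3-(3-methylbut-2-enyl)-6-{[(1S)-1-(3,4,5-trimethoxyphenyl)prop-2-en-1-yl]oxy}phenyl]ethenyl}oxy)dimethylsilane
Conditions: TBSOTf (1.5 equiv), Et3N (3 equiv), CH2Cl2, −78 to 0 °C
Reagents that add atoms: tert-butyldimethylsilyl trifluoromethanesulfonate, CC(C)(C)[Si](C)(C)OS(=O)(=O)C(F)(F)F
Why: Soft enolisation of a methyl ketone: the silyl triflate activates the carbonyl oxygen and triethylamine removes a methyl proton to give the only possible (terminal) silyl enol ether, while the excess amine keeps the medium basic so that neither the acetal nor the allylic benzylic ether is ionised.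

**Step 8**
Reactants: 13 tert-butyl({1-[4-methoxy-2-(methoxymethoxy)-3-(3-methylbut-2-enyl)-6-{[(1S)-1-(3,4,5-trimethoxyphenyl)prop-2-en-1-yl]oxy}phenyl]ethenyl}oxy)dimethylsilane
Product: 14 tert-butyl{[(2S)-7-methoxy-5-(methoxymethoxy)-6-(3-methylbut-2-enyl)-2-(3,4,5-trimethoxyphenyl)-2H-chromen-4-yl]oxy}dimethylsilane
Conditions: second-generation Grubbs catalyst RuCl2(=CHPh)(H2IMes)(PCy3) (10 mol %), degassed toluene (0.01 M), 70 °C, Ar sparge
Reagents that add atoms: none
Why: Ring-closing olefin metathesis of an enol ether with an alkene: the catalyst exchanges its benzylidene for the unhindered C2 vinyl group, the resulting alkylidene adds across the 1,1-disubstituted silyl enol ether to a ruthenacyclobutane, and cycloreversion gives the C3=C4 bond while the two terminal CH2 units leave as ethene. The closest known reaction type is the ring-closing metathesis of olefinic silyl enol ethers to cyclic silyl enol ethers, for example 4-silyloxy-1,2-dihydroquinolines from N-allyl-2-(1-silyloxyvinyl)anilines. Ring C closes as a six-membered ring in which C3 and C4 are the two alkene carbons retained from the vinyl group and the enol ether, the other four ring atoms (C4a, C8a, O1, C2) being connected beforehand, and the ortho disposition on ring A holds the two alkenes close. No stereocentre is formed, and C2, set in step 6 by the iridium catalyst, bears no bond that the neutral metathesis conditions break. The selectivity required is for the two terminal alkenes over the trisubstituted prenyl alkene, which the slow reaction of this catalyst with trisubstituted alkenes, the entropic advantage of six-membered closure, high dilution and continuous removal of ethene should secure. Because ring C emerges with C4 still masked as its silyl enol ether, the ketone can later be unveiled by protonation at C3 alone, so that no enolate able to expel the O1 phenoxide is ever formed.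

**Step 9**
Reactants: 14 tert-butyl{[(2S)-7-methoxy-5-(methoxymethoxy)-6-(3-methylbut-2-enyl)-2-(3,4,5-trimethoxyphenyl)-2H-chromen-4-yl]oxy}dimethylsilane
Product: 16 artoflavanone [(2S)-5-hydroxy-7-methoxy-6-(3-methylbut-2-enyl)-2-(3,4,5-trimethoxyphenyl)chroman-4-one], via 5-O-methoxymethyl flavanone 15 (not isolated)
Conditions: 2 M aq. HCl, MeOH/THF, rt
Reagents that add atoms: none
Why: Acid-catalysed hydrolysis: protonation of the silyl enol ether at C3 and loss of silicon unveils the C4 ketone without an enolate, and the methoxymethyl acetal peri to that carbonyl is then hydrolysed under the same dilute acid, conditions under which C2 should not epimerise and the C5 hydroxyl should not add to the prenyl alkene.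

**Compound list**
1 | 2',6'-dihydroxy-4'-methoxyacetophenone | CC(=O)c1c(O)cc(OC)cc1O | starting material
2 | 1-[2-hydroxy-4-methoxy-6-(methoxymethoxy)phenyl]ethanone | CC(=O)c1c(O)cc(OC)cc1OCOC | intermediate
3 | prenyl bromide (1-bromo-3-methylbut-2-ene) | CC(C)=CCBr | starting material
4 | 1-[4-methoxy-2-(methoxymethoxy)-6-(3-methylbut-2-enyloxy)phenyl]ethanone | CC(=O)c1c(OCC=C(C)C)cc(OC)cc1OCOC | intermediate
5 | 2-acetyl-5-methoxy-3-(methoxymethoxy)-6-(2-methylbut-3-en-2-yl)cyclohexa-2,4-dien-1-one (racemic ortho-dienone) | CC(=O)C1=C(OCOC)C=C(OC)C(C(C)(C)C=C)C1=O | intermediate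
6 | 2-acetyl-5-methoxy-3-(methoxymethoxy)-4-(3-methylbut-2-enyl)cyclohexa-2,5-dien-1-one (racemic para-dienone) | CC(=O)C1=C(OCOC)C(CC=C(C)C)C(OC)=CC1=O | intermediate
7 | 1-[6-hydroxy-4-methoxy-2-(methoxymethoxy)-3-(3-methylbut-2-enyl)phenyl]ethanone | CC(=O)c1c(O)cc(OC)c(CC=C(C)C)c1OCOC | intermediate
8 | methyl (E)-3,4,5-trimethoxycinnamate | COC(=O)/C=C/c1cc(OC)c(OC)c(OC)c1 | starting material
9 | (E)-3-(3,4,5-trimethoxyphenyl)prop-2-en-1-ol | OC/C=C/c1cc(OC)c(OC)c(OC)c1 | intermediate
10 | methyl (E)-3-(3,4,5-trimethoxyphenyl)prop-2-enyl carbonate | COC(=O)OC/C=C/c1cc(OC)c(OC)c(OC)c1 | intermediate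
11 | sodium 2-acetyl-5-methoxy-3-(methoxymethoxy)-4-(3-methylbut-2-enyl)phenolate | CC(=O)c1c([O-])cc(OC)c(CC=C(C)C)c1OCOC.[Na+] | intermediate
12 | 1-[4-methoxy-2-(methoxymethoxy)-3-(3-methylbut-2-enyl)-6-{[(1S)-1-(3,4,5-trimethoxyphenyl)prop-2-en-1-yl]oxy}phenyl]ethanone | C=C[C@@H](c1cc(OC)c(OC)c(OC)c1)Oc1cc(OC)c(CC=C(C)C)c(OCOC)c1C(C)=O | intermediate
13 | tert-butyldimethylsilyl enol ether of 12 (S; metathesis precursor) | C=C[C@@H](c1cc(OC)c(OC)c(OC)c1)Oc1cc(OC)c(CC=C(C)C)c(OCOC)c1C(=C)O[Si](C)(C)C(C)(C)C | intermediate
14 | (2S)-4-(tert-butyldimethylsilyloxy)-7-methoxy-5-(methoxymethoxy)-6-(3-methylbut-2-enyl)-2-(3,4,5-trimethoxyphenyl)-2H-chromene | COc1cc2c(c(OCOC)c1CC=C(C)C)C(O[Si](C)(C)C(C)(C)C)=C[C@@H](c1cc(OC)c(OC)c(OC)c1)O2 | intermediate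
15 | (2S)-7-methoxy-5-(methoxymethoxy)-6-(3-methylbut-2-enyl)-2-(3,4,5-trimethoxyphenyl)chroman-4-one | COc1cc2c(c(OCOC)c1CC=C(C)C)C(=O)C[C@@H](c1cc(OC)c(OC)c(OC)c1)O2 | intermediate
16 | artoflavanone, (2S)-5-hydroxy-7-methoxy-6-(3-methylbut-2-enyl)-2-(3,4,5-trimethoxyphenyl)chroman-4-one | COc1cc2c(c(O)c1CC=C(C)C)C(=O)C[C@@H](c1cc(OC)c(OC)c(OC)c1)O2 | target

**Step count.** Total: 9 steps. Longest linear sequence: 7 steps (steps 1, 2, 3, 6, 7, 8, 9).

**Steps most likely to fail**

Step 8. The alkylidene formed at the C2 vinyl group may add only slowly to the hindered, electron-rich enol ether next to the ortho methoxymethoxy group. Catalyst decay could then lead to alkene isomerisation or to cross-metathesis and ethenolysis at the prenyl group. The fallback abandons metathesis, sets out from 7 and comes back at 15.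
- 7 is heated with N,N-dimethylformamide dimethyl acetal (toluene, 100 °C) to give the enaminone (E)-3-(dimethylamino)-1-[6-hydroxy-4-methoxy-2-(methoxymethoxy)-3-(3-methylbut-2-enyl)phenyl]prop-2-en-1-one F1.
- Brief exposure to dilute HCl in CH2Cl2 should cyclise it, with loss of dimethylamine, to 7-methoxy-5-(methoxymethoxy)-6-(3-methylbut-2-enyl)-4H-chromen-4-one F2.
- Enantioselective conjugate addition of 3,4,5-trimethoxyphenylboronic acid should then give 15 (Pd(OCOCF3)2, t-BuPyOx in the antipode that delivers 2S, expected to be the R form, NH4PF6, H2O, ClCH2CH2Cl, 60 °C).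
- Step 9 then carries 15 to 16.

Step 6. The chelated, weakly nucleophilic ortho-acyl aryloxide may substitute slowly. Reversible ionisation of the branched ether at iridium could erode the branched selectivity and the enantiomeric purity, and methoxide transfer may compete. The fallback separates the asymmetric step from the C–O coupling, sets out from 10 and comes back at 12.
- 10 is treated with KOSiEt3 under [Ir(cod)Cl]2 and the antipodal (Ra,Rc,Rc) phosphoramidite (CH2Cl2, rt) to give triethyl{[(1R)-1-(3,4,5-trimethoxyphenyl)prop-2-en-1-yl]oxy}silane F3, a silyl ether that the catalyst cannot re-ionise.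
- Bu4NF in THF frees (R)-1-(3,4,5-trimethoxyphenyl)prop-2-en-1-ol F4.
- Mitsunobu etherification of F4 with phenol 7 (PPh3, diisopropyl azodicarboxylate, toluene, 0 °C) should proceed with inversion and give 12.

Step 9. While the slower acetal cleavage runs, the acid may add the freed C5 hydroxyl across the prenyl alkene, or reversibly open ring C and erode the configuration at C2. The fallback splits the operation into two non-protic cleavages, sets out from 14 and comes back at 16.
- Et3N·3HF (THF, 0 °C) should remove only the enol silyl group, and 15 is isolated.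
- ZnBr2 with n-PrSH (CH2Cl2, 0 °C) then transfers the methoxymethyl group from the chelated peri oxygen to sulfur and gives 16.
- No compound outside the compound list is made on this path (F0).

**Further compounds**
F1 | step 8 | (E)-3-(dimethylamino)-1-[6-hydroxy-4-methoxy-2-(methoxymethoxy)-3-(3-methylbut-2-enyl)phenyl]prop-2-en-1-one | CN(C)/C=C/C(=O)c1c(O)cc(OC)c(CC=C(C)C)c1OCOC
F2 | step 8 | 7-methoxy-5-(methoxymethoxy)-6-(3-methylbut-2-enyl)-4H-chromen-4-one | COc1cc2occc(=O)c2c(OCOC)c1CC=C(C)C
F3 | step 6 | triethyl{[(1R)-1-(3,4,5-trimethoxyphenyl)prop-2-en-1-yl]oxy}silane | C=C[C@H](c1cc(OC)c(OC)c(OC)c1)O[Si](CC)(CC)CC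
F4 | step 6 | (R)-1-(3,4,5-trimethoxyphenyl)prop-2-en-1-ol | C=C[C@H](c1cc(OC)c(OC)c(OC)c1)O
F0 | step 9 | none | none
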